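## Structural features

The target is a C20 dibromo diol made of two separate cyclohexanes, ring A (C2, C3, C4, C5, C6, C9) and ring B (C14, C15, C16, C17, C19, C20), joined through C9–C10, the (E)-C10=C11 alkene and the tertiary carbinol C12, which is bonded to C14. Ring A carries an exocyclic methylene (C1=C2), a gem-dimethyl carbon (C6) and two stereocentres, C5 (Br) and C9, which are 1,3-cis and both equatorial. Ring B carries C17 (CH3, OH) next to C19 (Br), and C14, whose exocyclic neighbour C12 (CH3, OH) is the sixth stereocentre; C17/C19 and C12/C14 are the two vicinal pairs, and the ring A and ring B clusters are too far apart to control each other. Fragile elements are the two secondary bromides, each flanked by a fully substituted carbon (elimination, 1,2-shifts, no access by substitution), the cis-bromohydrin C17/C19 (ring contraction under base), the tertiary allylic alcohol at C12 (ionization) and the 1,1-disubstituted alkene (migration into ring A). The real difficulty is ring B: bromine at C19 is cis to the C17 hydroxyl, the opposite of what halohydrin chemistry on a ring alkene delivers, and C12 must be set outside the ring in a defined relationship to C14. In the chair of ring B the C19 bromine, the C17 methyl and the C14 side chain are equatorial and the C17 oxygen is axial; this is the pattern left by closing C14–C20 through attack of a C12=C14 alkene on a C19/C20 bromonium ion with anti capture of oxygen at C12, and the key step exploits exactly this, with C17 taken from the chiral pool.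

## Logic of the disconnections

33 ⇒ 32. The O–Si bonds at O12 and O17 are cut last. Both tertiary hydroxyls must be masked while a carbanion is used to join the fragments. Nothing is gained in skeleton, but one mild operation releases both carbinols. The forward step must remove two tertiary silyl ethers without ionizing the allylic C12–O bond or eliminating HBr.

32 ⇒ 31 + 18. The C10=C11 double bond is cut. It is the only unsaturation between the two stereoclusters, it is (E), and C11 sits next to a quaternary carbon, so 18 cannot enolize. The cut gives two fragments of similar size, each with one cluster. The forward olefination must be E-selective and must add a hindered α-sulfonyl carbanion to a hindered aldehyde faster than base attacks either bromide.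

18 ⇒ 17 ⇒ 16 ⇒ 15. These are adjustments at C11 and O12: the C11 oxidation level is lowered, the two O–Si bonds are removed, and the carbonyl carbon bridging O11 and O12 is put back. The cyclic carbonate is the direct imprint of the ring closure, so no extra protecting steps appear before it. The forward steps need a base that spares the cis-bromohydrin ether and an oxidation that distinguishes the primary from the tertiary silyl ethers.

15 ⇒ 13 (through 14). The C14–C20 ring bond and the C12–O bond are cut together. This removes ring B, the dioxolanone and two stereocentres (C12, C14) and leaves an open chain with only C17 and C19. The forward step must create an electrophile at C20 without touching the more nucleophilic C12=C14 alkene, close through a chair, and add carbon and oxygen anti across a (Z)-alkene.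

13 ⇒ 11 (through 12). The C19–Br bond is cut. C19 is the α-carbon of an aldehyde, where bromine can be introduced under catalyst control. The forward step needs a catalyst that overrides the adjacent quaternary C17, no β-loss of the silyloxy group, and reduction before C19 can epimerize.

11 ⇒ 10 ⇒ 8. The C20 oxygen is removed back to the terminal vinyl group. The forward hydroboration must pick the monosubstituted alkene and leave the trisubstituted allylic carbonate alone; a separate oxidation then gives the aldehyde.

8 ⇒ 6 + 7; 6 ⇒ 5 ⇒ 3 + 4. The O–C(=O) bond of the carbonate and then the C12=C14 double bond are cut. This splits off the three-carbon unit C11–C13 as 4. The forward olefination must give the (Z)-trisubstituted alkene, because the alkene geometry becomes the C12 configuration in the key step.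

3 ⇒ 2 ⇒ 1. The C14 aldehyde is reconnected to an isopropylidene group and the O–Si bond is cut. This reaches 1, which supplies C17 with its methyl, its oxygen and the C19=C20 vinyl group. The forward ozonolysis must cleave only the trisubstituted alkene.

31 ⇒ 30 ⇒ 28 + 29; 28 ⇒ 27. The S–O bonds, the C10–S bond and the C10 oxidation level are adjusted. The forward steps need a sulfur oxidation that spares the exocyclic alkene and an ester reduction that does not epimerize the allylic C9.

27 ⇒ 26. The C6–C9 ring bond is cut and silicon is put back on C1. Ring A and C9 disappear and a single stereocentre (C5) remains. The forward step needs ionization at C6 assisted by the C5 bromine, a chair with bromine equatorial, and a (Z)-allylsilane so that C10 ends equatorial.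

26 ⇒ 25 ⇒ 24. The C5–Br bond is cut back to an epoxide, and the epoxide to the terminal alkene. The forward steps need an enantioselective epoxidation of the remote trisubstituted alkene and bromide opening at the secondary carbon with inversion.

24 ⇒ 22 + 23; 22 ⇒ 21; 21 ⇒ 19 + 20. The C1–C2 bond, the enol P–O bond and the C3–C4 bond are cut. This reaches three commercial compounds. The forward steps must fix and keep the enol geometry, which later becomes the C9 configuration.

## Other disconnections considered

Alternative 1: The cut goes through C17–C19 and C14–C20, so ring B is split into furan A1 (C14 to C17, the C18 methyl and a masked acetyl group for C12/C13) and acrylate A2 (C19, C20). In the forward direction a chiral Lewis acid-catalysed Diels–Alder reaction should give the endo oxanorbornene A3, whose methyl-bearing bridgehead already has the C17 configuration.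
- In its favour: ring B and the quaternary carbinol carbon arise in one catalytic step from cheap achiral materials, either enantiomer is accessible, and no cation is ever formed next to the C17 oxygen. On catalytic access and on freedom from the 1,2-shift risk A3 is the better of 15.
- Against it here: furan cycloadditions are reversible and 2,5-disubstituted furans are sluggish, so endo/exo and facial control are less secure than a chair closure. The bridging oxygen is bonded to C14 as well as C17, yet C14 must end as a CH with an equatorial side chain, which calls for a stereocontrolled reductive C–O cleavage. The C19 ester must become an equatorial bromide cis to the C17 oxygen, most plausibly by a radical decarboxylative bromination with no reliable stereocontrol. C12 would still have to be built from a ketone with only a remote ring to direct it.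
- Comparison: structurally A3 fixes one stereocentre of the ring B region where 15 fixes four. Mechanistically the cycloaddition is the safer single step. On step economy it should lose, because bridge opening, deoxygenation at C14, ester-to-bromide exchange and carbinol construction outnumber the three steps from 15 to 18.

Alternative 2: The cut is at C14–C15 and C19–C20, giving aldehyde A4 (C11 to C14 and C20, with C12 already a protected tertiary carbinol) and enone A5 (C15 to C19). In the forward direction an enamine Michael addition followed by intramolecular aldol condensation should give cyclohexenone A6, with C14 set by the amine catalyst next to the preset C12.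
- In its favour: the annulation is a well-precedented catalytic reaction, and the C12/C14 pair is controlled by the reagent, independent of any alkene geometry. On precedent it is the better of step 9; on control of C12/C14 it is the equal.
- Against it here: C17 and C19 are still trigonal in A6. A methyl group must be added to the ketone with the hydroxyl axial, and bromine must be placed at C19 equatorial, cis to that hydroxyl, with hydrogen at C20. That is a cis-bromohydrin, which neither halohydrin formation nor epoxide opening gives. The likely way through regioselective enolate bromination and addition to an α-bromo ketone has uncertain selectivity at both steps and gives a base-sensitive product.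
- Comparison: the stereochemical burden is moved from the C12/C14 pair, which the chosen plan handles by anti addition, to the C17/C19 pair, which the chosen plan takes from 1 and from a catalyst-controlled bromination. Step economy is no better, since A4 needs its own asymmetric synthesis and several steps separate A6 from the stage of 16.

Alternative 3: The cut is at C6–C9, so ring A is closed last. In the forward direction a Lewis acid ionizes the tertiary C6 hydroxyl of the open-chain bromohydrin A7 with help from the C5 bromine, the allylsilane carbon C9 attacks C6, and loss of silicon leaves the C1=C2 alkene. This gives alkyne A8, which must then be reduced to the (E)-alkene.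
- In its favour: ionization at a tertiary carbon next to bromine is the precedented mode. The C10≡C11 alkyne lets the halves be joined by acetylide or cross-coupling chemistry that is indifferent to the crowding around C12. On the fragment union it is arguably the better of step 22.
- Against it here: it leaves ring B, the harder half, unsolved, so it competes with steps 13 to 22 and not with step 9. The cationic closure would be the last skeletal step on the most valuable intermediate, with a tertiary propargylic silyl ether at C12 that can ionize under the same Lewis acid. The alkyne-to-(E)-alkene reduction must spare two secondary bromides and the 1,1-disubstituted alkene.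
- Comparison: it sets the same ring and the same stereocentre (C9) as step 18 of the chosen plan and is the equal on that count. The step count is about equal (one extra reduction against three sulfone-forming steps). The chosen plan runs the same kind of ionization early, on a small ester, where failure costs little.

Key step: step 9

Assumption: commercial (R)-(−)-linalool (1) of at least 95% ee is used; any minor enantiomer would appear after step 22 as a separable diastereomer.

Remark on the chemistry: the chair/anti-addition model delivers 12S,14S only from the (2Z,6R,7S) isomer 13, so the olefination must be Z-selective and the bromination must give 19S. The C17 oxygen is kept as a triethylsilyl ether, because an acyl group would open the bromonium ion at C19 by participation and a free hydroxyl would close an epoxide. A separate oxidation (step 7) is needed between hydroboration and α-bromination. 13 is triflated directly and not stored, to avoid epoxide closure and 1,3-silyl migration.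

## Steps

Step 1
Reactants: 1 (R)-linalool, (3R)-3,7-dimethylocta-1,6-dien-3-ol
Product: 2 triethyl{[(3R)-3,7-dimethylocta-1,6-dien-3-yl]oxy}silane
Conditions: Et3SiOTf, 2,6-lutidine, CH2Cl2, −78 → 0 °C
Reagents that add atoms: triethylsilyl trifluoromethanesulfonate, CC[Si](CC)(CC)OS(=O)(=O)C(F)(F)F
Why: Silylation of a tertiary alcohol with a silyl triflate and a hindered base; the ether must later sit next to a bromonium ion, where a silyl group is the least nucleophilic and least participating choice, and it can still be removed at the end with buffered fluoride.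

Step 2
Reactants: 2 triethyl{[(3R)-3,7-dimethylocta-1,6-dien-3-yl]oxy}silane
Product: 3 (4R)-4-methyl-4-(triethylsilyloxy)hex-5-enal
Conditions: O3, CH2Cl2/MeOH, Sudan Red 7B (indicator), −78 °C; then Me2S, −78 °C → rt
Reagents that add atoms: ozone, [O-][O+]=O
Why: Selective ozonolysis; the electron-rich trisubstituted alkene should react far faster than the vinyl group, which is monosubstituted, neopentylic and inductively deactivated by the silyloxy group, and the indicator marks the end point.

Step 3
Reactants: 3 (4R)-4-methyl-4-(triethylsilyloxy)hex-5-enal; 4 methyl 2-[bis(2,2,2-trifluoroethoxy)phosphoryl]propanoate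
Product: 5 methyl (2Z,6R)-2,6-dimethyl-6-(triethylsilyloxy)octa-2,7-dienoate
Conditions: 4, KN(SiMe3)2, 18-crown-6, THF, −78 °C
Reagents that add atoms: none
Why: Still–Gennari olefination; the electron-poor phosphonate and the dissociated potassium counter-ion make elimination from the kinetic adduct fast, so the (Z)-trisubstituted enoate (ester cis to the chain) should dominate.

Step 4
Reactants: 5 methyl (2Z,6R)-2,6-dimethyl-6-(triethylsilyloxy)octa-2,7-dienoate
Product: 6 (2Z,6R)-2,6-dimethyl-6-(triethylsilyloxy)octa-2,7-dien-1-ol
Conditions: i-Bu2AlH, CH2Cl2, −78 °C; aq. KNaC4H4O6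
Reagents that add atoms: none
Why: 1,2-Reduction of an α,β-unsaturated ester to the allylic alcohol; the alkene geometry and the silyl ether are untouched.

Step 5
Reactants: 6 (2Z,6R)-2,6-dimethyl-6-(triethylsilyloxy)octa-2,7-dien-1-ol; 7 di-tert-butyl dicarbonate
Product: 8 tert-butyl (2Z,6R)-2,6-dimethyl-6-(triethylsilyloxy)octa-2,7-dien-1-yl carbonate
Conditions: 7, 1-methylimidazole (10 mol %), toluene, rt
Reagents that add atoms: none
Why: O-tert-Butoxycarbonylation of a primary alcohol under nucleophilic catalysis; the carbonate is the internal oxygen nucleophile of the key step and is stable to the next four steps.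

Step 6
Reactants: 8 tert-butyl (2Z,6R)-2,6-dimethyl-6-(triethylsilyloxy)octa-2,7-dien-1-yl carbonate
Product: 10 tert-butyl (2Z,6R)-8-hydroxy-2,6-dimethyl-6-(triethylsilyloxy)oct-2-en-1-yl carbonate, via alkylborane 9 (not isolated)
Conditions: 9-BBN, THF, 0 °C → rt; then NaBO3·4H2O, H2O, rt
Reagents that add atoms: 9-borabicyclo[3.3.1]nonane, B1C2CCCC1CCC2 (atoms only in 9); sodium perborate, [Na+].[O-]OB=O (hydroxyl oxygen)
Why: Hydroboration–oxidation; the bulky dialkylborane should add only to the monosubstituted alkene with boron at the terminal C20 and leave the trisubstituted, carbonate-deactivated alkene alone, and perborate oxidizes the C–B bond without cleaving the carbonate.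

Step 7
Reactants: 10 tert-butyl (2Z,6R)-8-hydroxy-2,6-dimethyl-6-(triethylsilyloxy)oct-2-en-1-yl carbonate
Product: 11 tert-butyl (2Z,6R)-2,6-dimethyl-8-oxo-6-(triethylsilyloxy)oct-2-en-1-yl carbonate
Conditions: Dess–Martin periodinane, NaHCO3, CH2Cl2, 0 °C → rt
Reagents that add atoms: none
Why: Buffered Dess–Martin oxidation of a primary alcohol; neutral conditions keep the β-silyloxy aldehyde from eliminating.

Step 8
Reactants: 11 tert-butyl (2Z,6R)-2,6-dimethyl-8-oxo-6-(triethylsilyloxy)oct-2-en-1-yl carbonate
Product: 13 tert-butyl (2Z,6R,7S)-7-bromo-8-hydroxy-2,6-dimethyl-6-(triethylsilyloxy)oct-2-en-1-yl carbonate, via α-bromo aldehyde 12 (not isolated)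
Conditions: (2S,5S)-2,5-diphenylpyrrolidine (20 mol %), 4,4-dibromo-2,6-di-tert-butylcyclohexa-2,5-dien-1-one, PhCO2H (20 mol %), H2O, CH2Cl2/pentane, −40 °C; then NaBH4, MeOH, −40 → 0 °C
Reagents that add atoms: 4,4-dibromo-2,6-di-tert-butylcyclohexa-2,5-dien-1-one, CC(C)(C)C1=CC(Br)(Br)C=C(C(C)(C)C)C1=O
Why: Enamine-catalysed α-bromination of an aldehyde followed by in-situ borohydride reduction; in the (E)-enamine the phenyl group on the ring carbon next to the enamine double bond shields one face, so the (2S,5S) catalyst should deliver bromine to the Si face of C19 (19S in 13) under catalyst control, and immediate reduction prevents epimerization of 12.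

Step 9
Reactants: 13 tert-butyl (2Z,6R,7S)-7-bromo-8-hydroxy-2,6-dimethyl-6-(triethylsilyloxy)oct-2-en-1-yl carbonate
Product: 15 (4S)-4-[(1S,3S,4R)-3-bromo-4-methyl-4-(triethylsilyloxy)cyclohexyl]-4-methyl-1,3-dioxolan-2-one, via primary triflate 14 (not isolated)
Conditions: (CF3SO2)2O, 2,6-di-tert-butyl-4-methylpyridine, CH2Cl2, −78 °C; then (CF3)2CHOH, −78 → 0 °C
Reagents that add atoms: trifluoromethanesulfonic anhydride, O=S(=O)(OS(=O)(=O)C(F)(F)F)C(F)(F)F (atoms only in 14)
Why: Proposed new method: triflation of the C20 hydroxyl gives 14, and in the ionizing medium the C19 bromine should displace triflate from the back, so that a bromonium ion spans C19–C20 without any external brominating agent, which would have attacked the far more nucleophilic C12=C14 alkene first. C14 then opens the ion at the primary carbon C20 anti to bromine (six-membered closure, endo with respect to the bromonium ring and 6-exo with respect to the alkene, as in the neryl to α-terpinyl closure), and the carbonate carbonyl oxygen captures the developing C12 cation from the opposite alkene face (5-exo closure to the dioxolanone), after which isobutene is lost and the proton goes to the hindered base. The closest known reaction types are bromonium-initiated polyene cyclizations terminated by tert-butyl carbonates and bromine-assisted ionization of β-bromo alcohol derivatives at secondary or tertiary carbon; initiation at a primary carbon is the new element. C14 is controlled by the chair: anti opening forces the C19–Br bond equatorial, the preset 17R,19S pair then puts the C17 methyl equatorial and the C17 silyloxy group axial, and the alkene takes the equatorial position, which gives 14S. C12 is controlled by anti addition across the (Z)-alkene, which turns the alkene geometry into 12S relative to 14S. The step needs attack at C20 rather than five-membered closure at C19, and ring closure faster than a 1,2-shift from C17 to C19. The first should be secured by the neopentylic, inductively deactivated character of C19 next to the silyloxy carbon; the second by the proximity of the trisubstituted alkene in the chair, by the weakly donating silyl ether and by buffered low-temperature conditions.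

Step 10
Reactants: 15 (4S)-4-[(1S,3S,4R)-3-bromo-4-methyl-4-(triethylsilyloxy)cyclohexyl]-4-methyl-1,3-dioxolan-2-one
Product: 16 (2S)-2-[(1S,3S,4R)-3-bromo-4-methyl-4-(triethylsilyloxy)cyclohexyl]propane-1,2-diol
Conditions: K2CO3, MeOH, 0 °C → rt
Reagents that add atoms: none
Why: Methanolysis of a cyclic carbonate; the equatorial bromide has no anti-periplanar hydrogen and is cis to the side chain, so neither elimination nor backside displacement by the new alkoxides should compete, and the tertiary silyl ether survives.

Step 11
Reactants: 16 (2S)-2-[(1S,3S,4R)-3-bromo-4-methyl-4-(triethylsilyloxy)cyclohexyl]propane-1,2-diol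
Product: 17 1,2-bis(triethylsilyl) ether of 16, {[(2S)-2-[(1S,3S,4R)-3-bromo-4-methyl-4-(triethylsilyloxy)cyclohexyl]propane-1,2-diyl]bis(oxy)}bis(triethylsilane)
Conditions: Et3SiOTf, 2,6-lutidine, CH2Cl2, −78 → 0 °C
Reagents that add atoms: triethylsilyl trifluoromethanesulfonate, CC[Si](CC)(CC)OS(=O)(=O)C(F)(F)F
Why: Exhaustive silylation; the silyl triflate is reactive enough for the tertiary C12 hydroxyl, and all three oxygens now carry the same group.

Step 12
Reactants: 17 1,2-bis(triethylsilyl) ether of 16
Product: 18 (2S)-2-[(1S,3S,4R)-3-bromo-4-methyl-4-(triethylsilyloxy)cyclohexyl]-2-(triethylsilyloxy)propanal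
Conditions: (COCl)2, DMSO, CH2Cl2, −78 → −30 °C; then Et3N, −78 → 0 °C
Reagents that add atoms: none
Why: Swern oxidation applied directly to a primary triethylsilyl ether; activated DMSO cleaves the unhindered primary silyl ether and oxidizes it in one operation while the two tertiary silyl ethers persist, and the aldehyde has no α-hydrogen to lose.

Step 13
Reactants: 19 methyl acetoacetate; 20 1-bromo-3-methylbut-2-ene
Product: 21 methyl 7-methyl-3-oxooct-6-enoate
Conditions: NaH, THF, 0 °C; n-BuLi, 0 °C; then 20, 0 °C → rt; aq. HCl
Reagents that add atoms: none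
Why: γ-Alkylation of the acetoacetate dianion; the more basic terminal carbanion reacts with the allylic bromide, forming the C3–C4 bond.

Step 14
Reactants: 21 methyl 7-methyl-3-oxooct-6-enoate
Product: 22 methyl (2Z)-3-[(diethoxyphosphoryl)oxy]-7-methylocta-2,6-dienoate
Conditions: NaH, Et2O, 0 °C; (EtO)2P(O)Cl, 0 °C → rt
Reagents that add atoms: diethyl chlorophosphate, CCOP(=O)(Cl)OCC
Why: O-Phosphorylation of the chelated sodium enolate of a β-keto ester, which should fix the (Z) geometry (phosphate cis to the ester).

Step 15
Reactants: 22 methyl (2Z)-3-[(diethoxyphosphoryl)oxy]-7-methylocta-2,6-dienoate; 23 [(trimethylsilyl)methyl]magnesium chloride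
Product: 24 methyl (2Z)-7-methyl-3-[(trimethylsilyl)methyl]octa-2,6-dienoate
Conditions: 23, Ni(acac)2 (5 mol %), THF, 0 °C → rt
Reagents that add atoms: none
Why: Nickel-catalysed cross-coupling of an enol phosphate with a Grignard reagent, which proceeds with retention, so the silylmethyl group ends cis to the ester and the chain trans to it.

Step 16
Reactants: 24 methyl (2Z)-7-methyl-3-[(trimethylsilyl)methyl]octa-2,6-dienoate
Product: 25 methyl (2Z)-5-[(2R)-3,3-dimethyloxiran-2-yl]-3-[(trimethylsilyl)methyl]pent-2-enoate
Conditions: D-fructose-derived Shi ketone (30 mol %), KHSO5 (as 2KHSO5·KHSO4·K2SO4), K2CO3, Bu4NHSO4, MeCN/CH2(OMe)2/aq. Na2B4O7 buffer, 0 °C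
Reagents that add atoms: potassium peroxymonosulfate, [K+].[O-]S(=O)(=O)OO
Why: Shi epoxidation; the chiral dioxirane is electrophilic and should epoxidize only the electron-rich terminal alkene (the enoate is inert), and the D-fructose-derived ketone gives the (R)-epoxide of a 2-methylalk-2-ene through the spiro transition state.

Step 17
Reactants: 25 methyl (2Z)-5-[(2R)-3,3-dimethyloxiran-2-yl]-3-[(trimethylsilyl)methyl]pent-2-enoate
Product: 26 methyl (2Z,6S)-6-bromo-7-hydroxy-7-methyl-3-[(trimethylsilyl)methyl]oct-2-enoate
Conditions: Li2NiBr4, THF, 0 °C → rt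
Reagents that add atoms: dilithium tetrabromonickelate, [Li+].[Li+].[Ni+2].[Br-].[Br-].[Br-].[Br-]
Why: Epoxide opening by soft, nearly neutral bromide; attack should take place in an SN2 manner at the less substituted carbon with inversion, which sets C5 as S, whereas acidic bromide sources would go to the tertiary carbon.

Step 18
Reactants: 26 methyl (2Z,6S)-6-bromo-7-hydroxy-7-methyl-3-[(trimethylsilyl)methyl]oct-2-enoate
Product: 27 methyl (1R,3S)-3-bromo-2,2-dimethyl-6-methylidenecyclohexane-1-carboxylate
Conditions: SnCl4, CH2Cl2, −78 °C
Reagents that add atoms: none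
Why: Cationic cyclization started by Lewis-acid ionization of a tertiary alcohol with neighbouring-bromine assistance and ended by an allylsilane; the chair with bromine equatorial and the ester (trans to the tether on the alkene) equatorial sets C9 cis to C5–Br, and loss of silicon places the alkene exocyclic, with C5 itself never broken.

Step 19
Reactants: 27 methyl (1R,3S)-3-bromo-2,2-dimethyl-6-methylidenecyclohexane-1-carboxylate
Product: 28 [(1R,3S)-3-bromo-2,2-dimethyl-6-methylidenecyclohexyl]methanol
Conditions: i-Bu2AlH, CH2Cl2, −78 °C
Reagents that add atoms: none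
Why: Ester reduction with a non-basic hydride, so the allylic, α-ester C9–H is not epimerized and the alkene is not drawn into conjugation.

Step 20
Reactants: 28 [(1R,3S)-3-bromo-2,2-dimethyl-6-methylidenecyclohexyl]methanol; 29 1-phenyl-1H-tetrazole-5-thiol
Product: 30 5-({[(1R,3S)-3-bromo-2,2-dimethyl-6-methylidenecyclohexyl]methyl}sulfanyl)-1-phenyl-1H-tetrazole
Conditions: 29, PPh3, DIAD, THF, 0 °C → rt
Reagents that add atoms: none
Why: Mitsunobu thioetherification of a primary alcohol with an acidic heteroaryl thiol; the secondary bromide is not touched.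

Step 21
Reactants: 30 5-({[(1R,3S)-3-bromo-2,2-dimethyl-6-methylidenecyclohexyl]methyl}sulfanyl)-1-phenyl-1H-tetrazole
Product: 31 5-({[(1R,3S)-3-bromo-2,2-dimethyl-6-methylidenecyclohexyl]methyl}sulfonyl)-1-phenyl-1H-tetrazole
Conditions: H2O2 (30%), (NH4)6Mo7O24·4H2O (10 mol %), EtOH, 0 °C → rt
Reagents that add atoms: hydrogen peroxide, OO
Why: Molybdate-catalysed oxidation of sulfide to sulfone; the peroxomolybdate is selective for sulfur over a 1,1-disubstituted alkene.

Step 22
Reactants: 31 5-({[(1R,3S)-3-bromo-2,2-dimethyl-6-methylidenecyclohexyl]methyl}sulfonyl)-1-phenyl-1H-tetrazole; 18 (2S)-2-[(1S,3S,4R)-3-bromo-4-methyl-4-(triethylsilyloxy)cyclohexyl]-2-(triethylsilyloxy)propanal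
Product: 32 bis(triethylsilyl) ether of 33, triethyl{[(1R,2S,4S)-2-bromo-4-[(2S,3E)-4-[(1R,3S)-3-bromo-2,2-dimethyl-6-methylidenecyclohexyl]-2-(triethylsilyloxy)but-3-en-2-yl]-1-methylcyclohexyl]oxy}silane
Conditions: KN(SiMe3)2, DME, −60 °C; then 18, −60 °C → rt
Reagents that add atoms: none
Why: Julia–Kocienski olefination; the phenyltetrazolyl sulfone anion adds to the non-enolizable aldehyde, Smiles rearrangement and anti elimination of SO2 and the tetrazolone follow, and with a potassium base in DME and two branched partners the (E)-alkene should dominate.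

Step 23
Reactants: 32 bis(triethylsilyl) ether of 33
Product: 33 (1R,2S,4S)-2-bromo-4-[(2S,3E)-4-[(1R,3S)-3-bromo-2,2-dimethyl-6-methylidenecyclohexyl]-2-hydroxybut-3-en-2-yl]-1-methylcyclohexan-1-ol
Conditions: HF·pyridine, pyridine, THF, 0 °C → rt
Reagents that add atoms: none
Why: Fluoride-mediated cleavage of two tertiary triethylsilyl ethers under buffered, weakly acidic conditions, which avoids alkoxide chemistry at the cis-bromohydrin and ionization of the tertiary allylic alcohol.

## Compound list

1 | (R)-linalool, (3R)-3,7-dimethylocta-1,6-dien-3-ol | CC(C)=CCC[C@@](C)(O)C=C | starting material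
2 | triethyl{[(3R)-3,7-dimethylocta-1,6-dien-3-yl]oxy}silane | CC(C)=CCC[C@@](C)(O[Si](CC)(CC)CC)C=C | intermediate
3 | (4R)-4-methyl-4-(triethylsilyloxy)hex-5-enal | O=CCC[C@@](C)(O[Si](CC)(CC)CC)C=C | intermediate
4 | methyl 2-[bis(2,2,2-trifluoroethoxy)phosphoryl]propanoate | COC(=O)C(C)P(=O)(OCC(F)(F)F)OCC(F)(F)F | starting material
5 | methyl (2Z,6R)-2,6-dimethyl-6-(triethylsilyloxy)octa-2,7-dienoate | COC(=O)/C(C)=C\CC[C@@](C)(O[Si](CC)(CC)CC)C=C | intermediate
6 | (2Z,6R)-2,6-dimethyl-6-(triethylsilyloxy)octa-2,7-dien-1-ol | OC/C(C)=C\CC[C@@](C)(O[Si](CC)(CC)CC)C=C | intermediate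
7 | di-tert-butyl dicarbonate | CC(C)(C)OC(=O)OC(=O)OC(C)(C)C | starting material
8 | tert-butyl (2Z,6R)-2,6-dimethyl-6-(triethylsilyloxy)octa-2,7-dien-1-yl carbonate | CC(C)(C)OC(=O)OC/C(C)=C\CC[C@@](C)(O[Si](CC)(CC)CC)C=C | intermediate
9 | tert-butyl (2Z,6R)-8-(9-borabicyclo[3.3.1]nonan-9-yl)-2,6-dimethyl-6-(triethylsilyloxy)oct-2-en-1-yl carbonate | CC(C)(C)OC(=O)OC/C(C)=C\CC[C@@](C)(O[Si](CC)(CC)CC)CCB1C2CCCC1CCC2 | intermediate
10 | tert-butyl (2Z,6R)-8-hydroxy-2,6-dimethyl-6-(triethylsilyloxy)oct-2-en-1-yl carbonate | CC(C)(C)OC(=O)OC/C(C)=C\CC[C@@](C)(O[Si](CC)(CC)CC)CCO | intermediate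
11 | tert-butyl (2Z,6R)-2,6-dimethyl-8-oxo-6-(triethylsilyloxy)oct-2-en-1-yl carbonate | CC(C)(C)OC(=O)OC/C(C)=C\CC[C@@](C)(O[Si](CC)(CC)CC)CC=O | intermediate
12 | tert-butyl (2Z,6R,7R)-7-bromo-2,6-dimethyl-8-oxo-6-(triethylsilyloxy)oct-2-en-1-yl carbonate | CC(C)(C)OC(=O)OC/C(C)=C\CC[C@@](C)(O[Si](CC)(CC)CC)[C@@H](Br)C=O | intermediate
13 | tert-butyl (2Z,6R,7S)-7-bromo-8-hydroxy-2,6-dimethyl-6-(triethylsilyloxy)oct-2-en-1-yl carbonate | CC(C)(C)OC(=O)OC/C(C)=C\CC[C@@](C)(O[Si](CC)(CC)CC)[C@@H](Br)CO | intermediate
14 | (2S,3R,6Z)-2-bromo-8-[(tert-butoxycarbonyl)oxy]-3,7-dimethyl-3-(triethylsilyloxy)oct-6-en-1-yl trifluoromethanesulfonate | CC(C)(C)OC(=O)OC/C(C)=C\CC[C@@](C)(O[Si](CC)(CC)CC)[C@@H](Br)COS(=O)(=O)C(F)(F)F | intermediate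
15 | (4S)-4-[(1S,3S,4R)-3-bromo-4-methyl-4-(triethylsilyloxy)cyclohexyl]-4-methyl-1,3-dioxolan-2-one | O=C1OC[C@@](C)(O1)[C@H]1CC[C@@](C)(O[Si](CC)(CC)CC)[C@@H](Br)C1 | intermediate
16 | (2S)-2-[(1S,3S,4R)-3-bromo-4-methyl-4-(triethylsilyloxy)cyclohexyl]propane-1,2-diol | OC[C@@](C)(O)[C@H]1CC[C@@](C)(O[Si](CC)(CC)CC)[C@@H](Br)C1 | intermediate
17 | 1,2-bis(triethylsilyl) ether of 16 | CC[Si](CC)(CC)OC[C@@](C)(O[Si](CC)(CC)CC)[C@H]1CC[C@@](C)(O[Si](CC)(CC)CC)[C@@H](Br)C1 | intermediate
18 | (2S)-2-[(1S,3S,4R)-3-bromo-4-methyl-4-(triethylsilyloxy)cyclohexyl]-2-(triethylsilyloxy)propanal | O=C[C@@](C)(O[Si](CC)(CC)CC)[C@H]1CC[C@@](C)(O[Si](CC)(CC)CC)[C@@H](Br)C1 | intermediate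
19 | methyl acetoacetate (methyl 3-oxobutanoate) | COC(=O)CC(C)=O | starting material
20 | 1-bromo-3-methylbut-2-ene | CC(C)=CCBr | starting material
21 | methyl 7-methyl-3-oxooct-6-enoate | COC(=O)CC(=O)CCC=C(C)C | intermediate
22 | methyl (2Z)-3-[(diethoxyphosphoryl)oxy]-7-methylocta-2,6-dienoate | CCOP(=O)(OCC)O/C(CCC=C(C)C)=C\C(=O)OC | intermediate
23 | [(trimethylsilyl)methyl]magnesium chloride | C[Si](C)(C)C[Mg]Cl | starting material
24 | methyl (2Z)-7-methyl-3-[(trimethylsilyl)methyl]octa-2,6-dienoate | COC(=O)/C=C(\C[Si](C)(C)C)CCC=C(C)C | intermediate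
25 | methyl (2Z)-5-[(2R)-3,3-dimethyloxiran-2-yl]-3-[(trimethylsilyl)methyl]pent-2-enoate | COC(=O)/C=C(\C[Si](C)(C)C)CC[C@H]1OC1(C)C | intermediate
26 | methyl (2Z,6S)-6-bromo-7-hydroxy-7-methyl-3-[(trimethylsilyl)methyl]oct-2-enoate | COC(=O)/C=C(\C[Si](C)(C)C)CC[C@H](Br)C(C)(C)O | intermediate
27 | methyl (1R,3S)-3-bromo-2,2-dimethyl-6-methylidenecyclohexane-1-carboxylate | C=C1CC[C@H](Br)C(C)(C)[C@@H]1C(=O)OC | intermediate
28 | [(1R,3S)-3-bromo-2,2-dimethyl-6-methylidenecyclohexyl]methanol | C=C1CC[C@H](Br)C(C)(C)[C@@H]1CO | intermediate
29 | 1-phenyl-1H-tetrazole-5-thiol | Sc1nnnn1-c1ccccc1 | starting material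
30 | 5-({[(1R,3S)-3-bromo-2,2-dimethyl-6-methylidenecyclohexyl]methyl}sulfanyl)-1-phenyl-1H-tetrazole | C=C1CC[C@H](Br)C(C)(C)[C@@H]1CSc1nnnn1-c1ccccc1 | intermediate
31 | 5-({[(1R,3S)-3-bromo-2,2-dimethyl-6-methylidenecyclohexyl]methyl}sulfonyl)-1-phenyl-1H-tetrazole | C=C1CC[C@H](Br)C(C)(C)[C@@H]1CS(=O)(=O)c1nnnn1-c1ccccc1 | intermediate
32 | bis(triethylsilyl) ether of 33 | C=C1CC[C@H](Br)C(C)(C)[C@@H]1/C=C/[C@@](C)(O[Si](CC)(CC)CC)[C@H]1CC[C@@](C)(O[Si](CC)(CC)CC)[C@@H](Br)C1 | intermediate
33 | (1R,2S,4S)-2-bromo-4-[(2S,3E)-4-[(1R,3S)-3-bromo-2,2-dimethyl-6-methylidenecyclohexyl]-2-hydroxybut-3-en-2-yl]-1-methylcyclohexan-1-ol | C=C1CC[C@H](Br)C(C)(C)[C@@H]1/C=C/[C@@](C)(O)[C@H]1CC[C@@](C)(O)[C@@H](Br)C1 | target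

## Step count and least certain steps

Total step count: 23. Longest linear sequence: 14 steps (steps 1 to 12, then 22 and 23). The ring A branch (steps 13 to 21) has 9 steps before the union.

Step 9 (key step). What may go wrong: ionization of the primary triflate may be too slow, so that intermolecular displacement or loss of HBr takes over. Once the bromonium ion exists, migration of a C17 substituent to C19, driven by the silyloxy group, or five-membered closure at C19 may outrun the chair closure. Fallback (known chemistry), setting out from 13 and returning at 15: 13 is treated with NaH in THF at 0 °C to close the terminal epoxide tert-butyl (2Z,6R)-2-methyl-6-[(2R)-oxiran-2-yl]-6-(triethylsilyloxy)hept-2-en-1-yl carbonate F1 (inversion at C19). F1 is opened at the primary carbon with Li2NiBr4 in THF to the regioisomeric bromohydrin tert-butyl (2Z,6R,7S)-8-bromo-7-hydroxy-2,6-dimethyl-6-(triethylsilyloxy)oct-2-en-1-yl carbonate F2. The secondary hydroxyl of F2 is then triflated with (CF3SO2)2O and 2,6-di-tert-butyl-4-methylpyridine in CH2Cl2/(CF3)2CHOH. The C20 bromine displaces the secondary triflate with a second inversion, which is the classical mode of bromine participation, so the same bromonium ion results and carbonate-terminated closure should give 15. This removes the unprecedented ionization at a primary carbon but not the risk of a 1,2-shift.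

Step 8. What may go wrong: enamine formation at a neopentyl-type α-carbon may be slow, the enamine may expel the β-silyloxy group, the C17 centre may oppose the catalyst (poor facial selectivity), or 12 may epimerize before reduction. Fallback, setting out from 11 and returning at 13: 11 is oxidized with NaClO2, NaH2PO4 and 2-methylbut-2-ene to (3R,6Z)-8-[(tert-butoxycarbonyl)oxy]-3,7-dimethyl-3-(triethylsilyloxy)oct-6-enoic acid F3. F3 is converted through its pivaloyl mixed anhydride and the lithium salt of (4R)-4-benzyl-1,3-oxazolidin-2-one into the imide tert-butyl (2Z,6R)-8-[(4R)-4-benzyl-2-oxo-1,3-oxazolidin-3-yl]-2,6-dimethyl-8-oxo-6-(triethylsilyloxy)oct-2-en-1-yl carbonate F4. Its dibutylboron enolate (Bu2BOTf, i-Pr2NEt, −78 °C) is brominated with N-bromosuccinimide on the face away from the benzyl group to give tert-butyl (2Z,6R,7R)-8-[(4R)-4-benzyl-2-oxo-1,3-oxazolidin-3-yl]-7-bromo-2,6-dimethyl-8-oxo-6-(triethylsilyloxy)oct-2-en-1-yl carbonate F5. Reductive removal of the auxiliary with NaBH4 in THF/H2O at 0 °C should give 13.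

Step 17 (the same detour also bypasses step 18). What may go wrong: bromide may open the epoxide at the tertiary carbon (wrong regiochemistry), or the Lewis-acidic divalent nickel may trigger epoxide rearrangement; in step 18 loss of a proton from the β-bromo cation or protodesilylation may compete with ring closure. Fallback, setting out from 24 and returning at 27: 24 is epoxidized with the enantiomeric Shi ketone (from L-sorbose) to methyl (2Z)-5-[(2S)-3,3-dimethyloxiran-2-yl]-3-[(trimethylsilyl)methyl]pent-2-enoate F6. A Lewis acid-promoted epoxide–allylsilane cyclization (BF3·OEt2, CH2Cl2, −78 °C) should give methyl (1R,3S)-3-hydroxy-2,2-dimethyl-6-methylidenecyclohexane-1-carboxylate F7 with the hydroxyl equatorial. Dess–Martin oxidation gives methyl (1R)-2,2-dimethyl-6-methylidene-3-oxocyclohexane-1-carboxylate F8. Reduction with LiBH(s-Bu)3 at −78 °C from the equatorial side gives the axial alcohol methyl (1R,3R)-3-hydroxy-2,2-dimethyl-6-methylidenecyclohexane-1-carboxylate F9. An Appel reaction (CBr4, PPh3) with inversion should then give the equatorial bromide 27.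

Step 22. What may go wrong: addition of the hindered sulfonyl carbanion to the α-quaternary aldehyde may be slow, so that self-condensation of the sulfone or base-induced loss of HBr competes, with erosion of E selectivity. Fallback, setting out from 16 and 28 and returning at 32, with the roles of the partners exchanged: 16 is converted by Mitsunobu thioetherification with 29 (PPh3, DIAD; the diol may pass through its terminal epoxide, which the thiol opens at CH2) into (2S)-2-[(1S,3S,4R)-3-bromo-4-methyl-4-(triethylsilyloxy)cyclohexyl]-1-[(1-phenyl-1H-tetrazol-5-yl)sulfanyl]propan-2-ol F10. F10 is silylated with Et3SiOTf and 2,6-lutidine to 5-{[(2S)-2-[(1S,3S,4R)-3-bromo-4-methyl-4-(triethylsilyloxy)cyclohexyl]-2-(triethylsilyloxy)propyl]sulfanyl}-1-phenyl-1H-tetrazole F11, which is oxidized with buffered m-chloroperbenzoic acid to 5-{[(2S)-2-[(1S,3S,4R)-3-bromo-4-methyl-4-(triethylsilyloxy)cyclohexyl]-2-(triethylsilyloxy)propyl]sulfonyl}-1-phenyl-1H-tetrazole F12. 28 is oxidized with buffered Dess–Martin periodinane to (1R,3S)-3-bromo-2,2-dimethyl-6-methylidenecyclohexane-1-carbaldehyde F13, used at once to avoid epimerization at C9. Julia–Kocienski olefination of F13 with the anion of F12 (KN(SiMe3)2, DME, −60 °C) should give 32.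

## Further compounds

F1 | step 9 | tert-butyl (2Z,6R)-2-methyl-6-[(2R)-oxiran-2-yl]-6-(triethylsilyloxy)hept-2-en-1-yl carbonate | CC(C)(C)OC(=O)OC/C(C)=C\CC[C@@](C)(O[Si](CC)(CC)CC)[C@H]1CO1
F2 | step 9 | tert-butyl (2Z,6R,7S)-8-bromo-7-hydroxy-2,6-dimethyl-6-(triethylsilyloxy)oct-2-en-1-yl carbonate | CC(C)(C)OC(=O)OC/C(C)=C\CC[C@@](C)(O[Si](CC)(CC)CC)[C@H](O)CBr
F3 | step 8 | (3R,6Z)-8-[(tert-butoxycarbonyl)oxy]-3,7-dimethyl-3-(triethylsilyloxy)oct-6-enoic acid | CC(C)(C)OC(=O)OC/C(C)=C\CC[C@@](C)(O[Si](CC)(CC)CC)CC(=O)O
F4 | step 8 | tert-butyl (2Z,6R)-8-[(4R)-4-benzyl-2-oxo-1,3-oxazolidin-3-yl]-2,6-dimethyl-8-oxo-6-(triethylsilyloxy)oct-2-en-1-yl carbonate | CC(C)(C)OC(=O)OC/C(C)=C\CC[C@@](C)(O[Si](CC)(CC)CC)CC(=O)N1[C@H](Cc2ccccc2)COC1=O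
F5 | step 8 | tert-butyl (2Z,6R,7R)-8-[(4R)-4-benzyl-2-oxo-1,3-oxazolidin-3-yl]-7-bromo-2,6-dimethyl-8-oxo-6-(triethylsilyloxy)oct-2-en-1-yl carbonate | CC(C)(C)OC(=O)OC/C(C)=C\CC[C@@](C)(O[Si](CC)(CC)CC)[C@@H](Br)C(=O)N1[C@H](Cc2ccccc2)COC1=O
F6 | step 17 | methyl (2Z)-5-[(2S)-3,3-dimethyloxiran-2-yl]-3-[(trimethylsilyl)methyl]pent-2-enoate | COC(=O)/C=C(\C[Si](C)(C)C)CC[C@@H]1OC1(C)C
F7 | step 17 | methyl (1R,3S)-3-hydroxy-2,2-dimethyl-6-methylidenecyclohexane-1-carboxylate | C=C1CC[C@H](O)C(C)(C)[C@@H]1C(=O)OC
F8 | step 17 | methyl (1R)-2,2-dimethyl-6-methylidene-3-oxocyclohexane-1-carboxylate | C=C1CCC(=O)C(C)(C)[C@@H]1C(=O)OC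
F9 | step 17 | methyl (1R,3R)-3-hydroxy-2,2-dimethyl-6-methylidenecyclohexane-1-carboxylate | C=C1CC[C@@H](O)C(C)(C)[C@@H]1C(=O)OC
F10 | step 22 | (2S)-2-[(1S,3S,4R)-3-bromo-4-methyl-4-(triethylsilyloxy)cyclohexyl]-1-[(1-phenyl-1H-tetrazol-5-yl)sulfanyl]propan-2-ol | c1ccc(cc1)-n1nnnc1SC[C@@](C)(O)[C@H]1CC[C@@](C)(O[Si](CC)(CC)CC)[C@@H](Br)C1
F11 | step 22 | 5-{[(2S)-2-[(1S,3S,4R)-3-bromo-4-methyl-4-(triethylsilyloxy)cyclohexyl]-2-(triethylsilyloxy)propyl]sulfanyl}-1-phenyl-1H-tetrazole | c1ccc(cc1)-n1nnnc1SC[C@@](C)(O[Si](CC)(CC)CC)[C@H]1CC[C@@](C)(O[Si](CC)(CC)CC)[C@@H](Br)C1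
F12 | step 22 | 5-{[(2S)-2-[(1S,3S,4R)-3-bromo-4-methyl-4-(triethylsilyloxy)cyclohexyl]-2-(triethylsilyloxy)propyl]sulfonyl}-1-phenyl-1H-tetrazole | c1ccc(cc1)-n1nnnc1S(=O)(=O)C[C@@](C)(O[Si](CC)(CC)CC)[C@H]1CC[C@@](C)(O[Si](CC)(CC)CC)[C@@H](Br)C1
F13 | step 22 | (1R,3S)-3-bromo-2,2-dimethyl-6-methylidenecyclohexane-1-carbaldehyde | C=C1CC[C@H](Br)C(C)(C)[C@@H]1C=O
A1 | alternative 1 | 2-methyl-5-(2-methyl-1,3-dioxolan-2-yl)furan | Cc1ccc(o1)C1(C)OCCO1
A2 | alternative 1 | 2,2,2-trifluoroethyl acrylate | C=CC(=O)OCC(F)(F)F
A3 | alternative 1 | 2,2,2-trifluoroethyl endo-1-methyl-4-(2-methyl-1,3-dioxolan-2-yl)-7-oxabicyclo[2.2.1]hept-5-ene-2-carboxylate, R at the methyl-bearing bridgehead | C[C@]12C=C[C@](O1)(C[C@H]2C(=O)OCC(F)(F)F)C1(C)OCCO1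
A4 | alternative 2 | 2-[(4S)-2,2,4-trimethyl-1,3-dioxolan-4-yl]acetaldehyde | CC1(C)OC[C@@](C)(O1)CC=O
A5 | alternative 2 | but-3-en-2-one | CC(=O)C=C
A6 | alternative 2 | (4S)-4-[(4S)-2,2,4-trimethyl-1,3-dioxolan-4-yl]cyclohex-2-en-1-one | CC1(C)OC[C@@](C)(O1)[C@H]1CCC(=O)C=C1
A7 | alternative 3 | open-chain precursor of A8: C5 bromide and C6 tertiary alcohol, (Z)-C2=C9 allylsilane with Me3SiCH2 on C2, C10≡C11 alkyne, C12 and ring B as in 32 | C[Si](C)(C)C/C(CC[C@H](Br)C(C)(C)O)=C\C#C[C@@](C)(O[Si](CC)(CC)CC)[C@H]1CC[C@@](C)(O[Si](CC)(CC)CC)[C@@H](Br)C1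
A8 | alternative 3 | 10,11-didehydro analogue of 32 (C10≡C11 alkyne, bis(triethylsilyl) ether) | C=C1CC[C@H](Br)C(C)(C)[C@@H]1C#C[C@@](C)(O[Si](CC)(CC)CC)[C@H]1CC[C@@](C)(O[Si](CC)(CC)CC)[C@@H](Br)C1
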